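The tridepside is cut through its central ring. Ring B carries the ester carbonyl on C1, OH on C2, an acyloxy group on C4 and CH3 on C6. This resorcylate pattern maps onto an alkynoate (C1, C6) plus a 1,1,3-trioxygenated butadiene (C2–C5). A single [4+2] cycloaddition–aromatisation forms C1–C2 and C5–C6, builds ring B and unites both halves with the two depside esters already in place. Its precursors are the but-2-ynoate of the ring C phenol and a silyl ketene acetal diene whose C3 oxygen bears the dibenzylated ring A acyl group. Both come from methyl orsellinate. Hydrogenolysis of the benzyl ethers completes the synthesis.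

Key step: step 9

Remark on the chemistry: the target has no stereocentre, stereogenic axis or stereogenic double bond. It is one achiral compound, so no enantiocontrol is needed. The transient stereoelements of the route (enol ester and ketene acetal geometry, the ketal carbon of the cycloadduct) are erased on aromatisation. Direct methylation of methyl orsellinate would go to O4, so ring C is made by a protect/methylate/deprotect sequence.

Step 1
Reactants: 1 methyl orsellinate (methyl 2,4-dihydroxy-6-methylbenzoate)
Product: 2 methyl 4-(benzyloxy)-2-hydroxy-6-methylbenzoate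
Conditions: BnBr (1.05 equiv), K2CO3, acetone, reflux
Reagents that add atoms: benzyl bromide, BrCc1ccccc1
Why: Williamson ether synthesis in which the C2–OH, held in a hydrogen bond to the ester carbonyl, stays unreactive toward one equivalent of halide and a weak base, so only the free C4–OH should be benzylated.

Step 2
Reactants: 2 methyl 4-(benzyloxy)-2-hydroxy-6-methylbenzoate
Product: 3 methyl 4-(benzyloxy)-2-methoxy-6-methylbenzoate
Conditions: MeI (3 equiv), K2CO3, DMF, 50 °C
Reagents that add atoms: methyl iodide, CI
Why: Williamson O-methylation of the remaining chelated phenol under more forcing conditions, the temporary benzyl group on O4 ensuring that the methyl ends up on O2 and not on the intrinsically more reactive O4.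

Step 3
Reactants: 3 methyl 4-(benzyloxy)-2-methoxy-6-methylbenzoate
Product: 4 methyl 4-hydroxy-2-methoxy-6-methylbenzoate (ring C phenol)
Conditions: H2 (1 atm), 10% Pd/C, EtOAc–MeOH, rt
Reagents that add atoms: none
Why: Catalytic hydrogenolysis of a benzyl aryl ether, under which the methyl ester, the aryl methyl ether and the arene are inert.

Step 4
Reactants: 4 methyl 4-hydroxy-2-methoxy-6-methylbenzoate, 5 but-2-ynoic acid
Product: 6 methyl 4-(but-2-ynoyloxy)-2-methoxy-6-methylbenzoate (ring C but-2-ynoate)
Conditions: DCC (1.1 equiv), DMAP (5 mol%), CH2Cl2, 0 °C to rt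
Reagents that add atoms: none
Why: Steglich esterification, the usual access to aryl alk-2-ynoates, with low temperature and only catalytic DMAP to suppress base-induced isomerisation to the allenoate.

Step 5
Reactants: 1 methyl orsellinate
Product: 7 methyl 2,4-bis(benzyloxy)-6-methylbenzoate
Conditions: BnBr (2.5 equiv), K2CO3 (3 equiv), DMF, 70 °C
Reagents that add atoms: benzyl bromide, BrCc1ccccc1
Why: Double Williamson ether synthesis, in which excess halide and heating in DMF should also alkylate the chelated C2–OH.

Step 6
Reactants: 7 methyl 2,4-bis(benzyloxy)-6-methylbenzoate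
Product: 8 2,4-bis(benzyloxy)-6-methylbenzoic acid
Conditions: KOH, DMSO–H2O, 100 °C; then cold 1 M HCl
Reagents that add atoms: potassium hydroxide, [K+].[OH-] (oxygen of the carboxyl OH)
Why: Saponification of a di-ortho-substituted benzoate, driven by hot hydroxide in aqueous DMSO, conditions to which benzyl ethers are stable.

Step 7
Reactants: 8 2,4-bis(benzyloxy)-6-methylbenzoic acid, 9 methyl acetoacetate
Product: 11 methyl (E)-3-{[2,4-bis(benzyloxy)-6-methylbenzoyl]oxy}but-2-enoate, via aroyl chloride 10 (not isolated)
Conditions: (COCl)2 (1.2 equiv), DMF (cat.), CH2Cl2, 0 °C to rt, evaporate; then 9 (1.3 equiv), Et3N (1.5 equiv), DMPU–CH2Cl2, 0 °C to rt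
Reagents that add atoms: oxalyl chloride, O=C(Cl)C(=O)Cl (its chlorine appears only in intermediate 10)
Why: DMF-catalysed acid chloride formation followed by kinetic O-acylation of the ammonium enolate of a β-keto ester in a dipolar aprotic medium (enol ester formation); the hard, di-ortho-substituted aroyl chloride favours attack by oxygen, the hindered enol ester should not pass its acyl group on to carbon, DMAP is left out because it promotes O-to-C migration, and the enol ester geometry (mainly E expected) does not matter for step 8.

Step 8
Reactants: 11 methyl (E)-3-{[2,4-bis(benzyloxy)-6-methylbenzoyl]oxy}but-2-enoate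
Product: 12 4-methoxy-4-(trimethylsilyloxy)buta-1,3-dien-2-yl 2,4-bis(benzyloxy)-6-methylbenzoate (ketene acetal drawn Z)
Conditions: TMSCl (2 equiv), then LDA (commercial solution, 1.05 equiv, slow addition), THF, −78 °C; evaporate, pentane, filter under Ar; used crude
Reagents that add atoms: chlorotrimethylsilane, C[Si](C)(C)Cl
Why: Kinetic γ-deprotonation of a β-oxygenated crotonate and O-silylation of the dienolate, the standard preparation of 3-alkoxy- and 3-silyloxy-1-methoxy-1-silyloxybutadienes; the internal silyl chloride quench traps the dienolate before acyl transfer, the di-ortho-substituted aroyl carbonyl is shielded from the amide, and one equivalent of base leaves the less acidic ring A methyl untouched.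

Step 9
Reactants: 6 methyl 4-(but-2-ynoyloxy)-2-methoxy-6-methylbenzoate, 12 4-methoxy-4-(trimethylsilyloxy)buta-1,3-dien-2-yl 2,4-bis(benzyloxy)-6-methylbenzoate
Product: 15 methyl 4-{[4-{[2,4-bis(benzyloxy)-6-methylbenzoyl]oxy}-2-hydroxy-6-methylbenzoyl]oxy}-2-methoxy-6-methylbenzoate (ring A di-O-benzyl tridepside), via cyclohexadiene ketal cycloadduct 13 (not isolated), via ring B cyclohexadienone 14 (not isolated)
Conditions: 12 (2 equiv), PhMe (ca. 2 M), sealed tube, 120 °C; then 1 M aq. HCl–THF, rt
Reagents that add atoms: none
Why: Proposed new method: the ketene acetal terminus raises the diene HOMO and, together with the C3 oxygen, places the largest coefficient on the terminal CH2 (future C5), which should attack the methyl-bearing β-carbon of the electron-poor aryl ynoate (future C6) while the acetal carbon (C2) bonds to the α-carbon (C1) in an asynchronous normal-electron-demand Diels–Alder reaction, so ring B is closed by an intermolecular [4+2] cycloaddition giving 1,4-cyclohexadiene 13. The closest known reaction type is the Diels–Alder/aromatisation of 1-alkoxy-1,3-bis(silyloxy)butadienes and 1,1-dialkoxy-3-silyloxybutadienes with alk-2-ynoates to resorcylates; what is new is the aroyl group on the C3 oxygen, whose weaker donation is offset by heat, high concentration, excess diene and the better acceptor quality of an aryl ester. Dilute acid should ionise the doubly allylic mixed ketal of 13 with loss of methanol, desilylation then gives cross-conjugated dienone 14, and enolisation through the C5 methylene delivers the phenol, the retained oxygen being the silylated one as in related annulations of methyl silyl ketene acetals. No stereocentre has to be controlled, since the racemic ketal carbon of 13 and the ketene acetal geometry disappear on aromatisation. The selectivity required is regiochemical (OH and CH3 both ortho to the new ester carbon) and is secured by the polarity match of the nucleophilic CH2 terminus and the electrophilic β-carbon. The hindered aryl and enol ester carbonyls, the methyl ester and the benzyl ethers should be inert to neutral thermolysis and brief dilute acid.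

Step 10
Reactants: 15 ring A di-O-benzyl tridepside
Product: 16 methyl 4-{[4-{[2,4-dihydroxy-6-methylbenzoyl]oxy}-2-hydroxy-6-methylbenzoyl]oxy}-2-methoxy-6-methylbenzoate (target)
Conditions: H2 (1 atm), 10% Pd/C, EtOAc–THF, rt
Reagents that add atoms: none
Why: Catalytic hydrogenolysis of the two benzyl aryl ethers, the customary closing step for depsides, run in a non-nucleophilic solvent so that the aryl esters cannot transesterify.

Compound list
1 | methyl orsellinate (methyl 2,4-dihydroxy-6-methylbenzoate) | COC(=O)c1c(C)cc(O)cc1O | starting material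
2 | methyl 4-(benzyloxy)-2-hydroxy-6-methylbenzoate | COC(=O)c1c(C)cc(OCc2ccccc2)cc1O | intermediate
3 | methyl 4-(benzyloxy)-2-methoxy-6-methylbenzoate | COC(=O)c1c(C)cc(OCc2ccccc2)cc1OC | intermediate
4 | methyl 4-hydroxy-2-methoxy-6-methylbenzoate | COC(=O)c1c(C)cc(O)cc1OC | intermediate
5 | but-2-ynoic acid | CC#CC(=O)O | starting material
6 | methyl 4-(but-2-ynoyloxy)-2-methoxy-6-methylbenzoate | COC(=O)c1c(C)cc(OC(=O)C#CC)cc1OC | intermediate
7 | methyl 2,4-bis(benzyloxy)-6-methylbenzoate | COC(=O)c1c(C)cc(OCc2ccccc2)cc1OCc1ccccc1 | intermediate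
8 | 2,4-bis(benzyloxy)-6-methylbenzoic acid | OC(=O)c1c(C)cc(OCc2ccccc2)cc1OCc1ccccc1 | intermediate
9 | methyl acetoacetate | COC(=O)CC(C)=O | starting material
10 | 2,4-bis(benzyloxy)-6-methylbenzoyl chloride (not isolated) | ClC(=O)c1c(C)cc(OCc2ccccc2)cc1OCc1ccccc1 | intermediate
11 | methyl (E)-3-{[2,4-bis(benzyloxy)-6-methylbenzoyl]oxy}but-2-enoate | C/C(OC(=O)c1c(C)cc(OCc2ccccc2)cc1OCc1ccccc1)=C\C(=O)OC | intermediate
12 | 4-methoxy-4-(trimethylsilyloxy)buta-1,3-dien-2-yl 2,4-bis(benzyloxy)-6-methylbenzoate (drawn Z) | C=C(OC(=O)c1c(C)cc(OCc2ccccc2)cc1OCc1ccccc1)/C=C(/OC)O[Si](C)(C)C | intermediate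
13 | methyl 4-{[4-{[2,4-bis(benzyloxy)-6-methylbenzoyl]oxy}-6-methoxy-2-methyl-6-(trimethylsilyloxy)cyclohexa-1,4-diene-1-carbonyl]oxy}-2-methoxy-6-methylbenzoate (racemic at the ketal carbon, not isolated) | COC(=O)c1c(C)cc(OC(=O)C2=C(C)CC(OC(=O)c3c(C)cc(OCc4ccccc4)cc3OCc3ccccc3)=CC2(OC)O[Si](C)(C)C)cc1OC | intermediate
14 | methyl 4-{[4-{[2,4-bis(benzyloxy)-6-methylbenzoyl]oxy}-2-methyl-6-oxocyclohexa-1,4-diene-1-carbonyl]oxy}-2-methoxy-6-methylbenzoate (not isolated) | COC(=O)c1c(C)cc(OC(=O)C2=C(C)CC(OC(=O)c3c(C)cc(OCc4ccccc4)cc3OCc3ccccc3)=CC2=O)cc1OC | intermediate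
15 | methyl 4-{[4-{[2,4-bis(benzyloxy)-6-methylbenzoyl]oxy}-2-hydroxy-6-methylbenzoyl]oxy}-2-methoxy-6-methylbenzoate | COC(=O)c1c(C)cc(OC(=O)c2c(C)cc(OC(=O)c3c(C)cc(OCc4ccccc4)cc3OCc3ccccc3)cc2O)cc1OC | intermediate
16 | methyl 4-{[4-{[2,4-dihydroxy-6-methylbenzoyl]oxy}-2-hydroxy-6-methylbenzoyl]oxy}-2-methoxy-6-methylbenzoate (CNP0503951.0, achiral) | COC(=O)c1c(C)cc(OC(=O)c2c(C)cc(OC(=O)c3c(C)cc(O)cc3O)cc2O)cc1OC | target

Total step count: 10.
Longest linear sequence: 6 steps (steps 1–4, 9, 10, or steps 5–8, 9, 10).

Steps most likely to fail

Risk 1, step 9. The acyloxy diene may be too weak a donor. Thermal decay of the ketene acetal (protodesilylation, O-to-C silyl shift) could then outrun cycloaddition with the β-methyl ynoate. The fallback uses known chemistry: it keeps the benzannulation and moves the A–B ester formation behind it. Setting out from 6, heating with purchased 1-methoxy-1,3-bis(trimethylsilyloxy)buta-1,3-diene F1, the established resorcylate-forming partner of alk-2-ynoates, followed by acidic work-up should give the ring B/C didepside methyl 4-[(2,4-dihydroxy-6-methylbenzoyl)oxy]-2-methoxy-6-methylbenzoate F2. Its unchelated C4–OH is then acylated with one equivalent of aroyl chloride 10 (Et3N, CH2Cl2, 0 °C), the C2–OH being held by the ester carbonyl. This rejoins the route at 15.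

Risk 2, step 8. Three processes may compete with γ-deprotonation and silylation: acyl transfer from the vinylogous anhydride to the dienolate or to the amide base, an anionic O-to-C acyl shift, and lateral deprotonation of the ring A methyl. The fallback drops the diene and assembles the same product by classical depside esterifications. Setting out from 8 (through 10), selective acylation of the unchelated C4–OH of purchased 2,4-dihydroxy-6-methylbenzaldehyde F3 (Et3N, CH2Cl2) should give 4-formyl-3-hydroxy-5-methylphenyl 2,4-bis(benzyloxy)-6-methylbenzoate F4. Pinnick oxidation (NaClO2, NaH2PO4, 2-methylbut-2-ene, aq. t-BuOH) gives 4-{[2,4-bis(benzyloxy)-6-methylbenzoyl]oxy}-2-hydroxy-6-methylbenzoic acid F5. Condensation of F5 with phenol 4 by trifluoroacetic anhydride in toluene rejoins the route at 15.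

Risk 3, step 7. The hindered aroyl chloride may react sluggishly, or acylation may drift from oxygen to carbon of the ambident enolate.

Further compounds
F1 | step 9 | 1-methoxy-1,3-bis(trimethylsilyloxy)buta-1,3-diene (purchased) | C=C(O[Si](C)(C)C)/C=C(/OC)O[Si](C)(C)C
F2 | step 9 | methyl 4-[(2,4-dihydroxy-6-methylbenzoyl)oxy]-2-methoxy-6-methylbenzoate | COC(=O)c1c(C)cc(OC(=O)c2c(C)cc(O)cc2O)cc1OC
F3 | step 8 | 2,4-dihydroxy-6-methylbenzaldehyde (purchased) | O=Cc1c(C)cc(O)cc1O
F4 | step 8 | 4-formyl-3-hydroxy-5-methylphenyl 2,4-bis(benzyloxy)-6-methylbenzoate | O=Cc1c(C)cc(OC(=O)c2c(C)cc(OCc3ccccc3)cc2OCc2ccccc2)cc1O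
F5 | step 8 | 4-{[2,4-bis(benzyloxy)-6-methylbenzoyl]oxy}-2-hydroxy-6-methylbenzoic acid | OC(=O)c1c(C)cc(OC(=O)c2c(C)cc(OCc3ccccc3)cc2OCc2ccccc2)cc1O
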